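**Plan**

- Retrosynthesis: first cut the bond between the heptyl CH2 and ring carbon C-4 of ring A (the hydroxymethyl furan-2,5-dione); then the ring-closing C–O bond and the C–CO2 bond on the stereocentre-bearing ring carbon of ring B (the oxohexyl furan-2,5-dione, built from a β-keto ester); last the C–CH2CO2R bond at the stereocentre.
- Enabling feature: in ring A the C-3=C-4 double bond lies between two carbonyls and C-4 carries only a CH2. A 3-(silyloxymethyl)furan-2,5-dione with C-4 unsubstituted should therefore accept a nucleophilic primary radical at C-4. The radical is born on the CH2 next to the stereocentre from an acid whose carboxyl carbon leaves as CO2.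
- Forward order: auxiliary alkylation → (S)-2-pentylsuccinate half-ester → β-keto ester → alkylation with bromohexanone, ketal → enol triflate → carbonylation → acid closes ring B → decarboxylative radical addition joins the furan-derived ring A anhydride → sulfoxide elimination restores the ring A double bond → desilylation.
- Helpers and their removal: the extra carboxyl carbon (lost as CO2), the 2-pyridylthio group (lost in step 14), the dioxolane (step 9) and the silyl ether (step 15).
- Stereochemistry: the single (S) centre comes from the (R)-4-benzyloxazolidinone-directed alkylation in step 2; no later step breaks a bond to it or enolises it.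

Key step: step 13

Remark: 1-bromohexan-2-one is taken as a catalogue compound (otherwise one step from hexan-2-one by bromination in methanol); the target is handled throughout as the open hydroxymethyl anhydride, so the alcohol is released last and without aqueous base.

**Route**

Step 1
Reactants: 1 (4R)-4-benzyl-1,3-oxazolidin-2-one; 2 heptanoyl chloride
Product: 3 (4R)-4-benzyl-3-heptanoyl-1,3-oxazolidin-2-one
Conditions: n-BuLi, THF, −78 °C; then 2, −78 → 0 °C
Reagents that add atoms: none
Why: N-acylation of the lithiated oxazolidinone by the acid chloride (attachment of the Evans auxiliary), in which no stereocentre is formed.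

Step 2
Reactants: 3 (4R)-4-benzyl-3-heptanoyl-1,3-oxazolidin-2-one; 4 tert-butyl bromoacetate
Product: 5 tert-butyl (3S)-3-{[(4R)-4-benzyl-2-oxo-1,3-oxazolidin-3-yl]carbonyl}octanoate
Conditions: NaN(SiMe3)2, THF, −78 °C; then 4, −78 → −40 °C
Reagents that add atoms: none
Why: Evans asymmetric alkylation, in which the chelated (Z)-sodium enolate should be alkylated by the reactive bromoacetate on the face opposite the benzyl group of the (R)-auxiliary, setting the (S) centre that becomes the only stereocentre of the target.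

Step 3
Reactants: 5 tert-butyl (3S)-3-{[(4R)-4-benzyl-2-oxo-1,3-oxazolidin-3-yl]carbonyl}octanoate
Product: 6 (2S)-4-tert-butoxy-4-oxo-2-pentylbutanoic acid
Conditions: LiOH, H2O2, THF/H2O, 0 °C; Na2SO3; HCl to pH 2
Reagents that add atoms: hydrogen peroxide (OO)
Why: Hydroperoxide cleavage of the N-acyloxazolidinone, in which LiOOH attacks the exocyclic carbonyl selectively and should leave the tert-butyl ester and the α-stereocentre untouched.

Step 4
Reactants: 6 (2S)-4-tert-butoxy-4-oxo-2-pentylbutanoic acid; 7 3-tert-butoxy-3-oxopropanoic acid (mono-tert-butyl malonate)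
Product: 9 di-tert-butyl (4S)-3-oxo-4-pentylhexanedioate, via acyl imidazolide 8 (not isolated)
Conditions: CDI, THF, rt; then 7, MgCl2, Et3N, MeCN, rt → 40 °C
Reagents that add atoms: none
Why: Masamune–Brooks decarboxylative Claisen homologation, in which the acyl imidazolide acylates the magnesium enolate of the malonate half-ester under nearly neutral conditions so that the α-stereocentre should not epimerise.

Step 5
Reactants: 9 di-tert-butyl (4S)-3-oxo-4-pentylhexanedioate; 10 1-bromohexan-2-one
Product: 11 di-tert-butyl (4S)-3-oxo-2-(2-oxohexyl)-4-pentylhexanedioate (mixture of C-2 epimers)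
Conditions: NaH, THF, 0 °C; then 10, 0 °C → rt
Reagents that add atoms: none
Why: C-alkylation of the β-keto ester sodium enolate by an α-bromo ketone (SN2); the new C-2 centre is erased in step 7, and one equivalent of base enolises only the carbon between the two carbonyls, not the (S) centre.

Step 6
Reactants: 11 di-tert-butyl (4S)-3-oxo-2-(2-oxohexyl)-4-pentylhexanedioate
Product: 12 di-tert-butyl (4S)-2-[(2-butyl-1,3-dioxolan-2-yl)methyl]-3-oxo-4-pentylhexanedioate
Conditions: (Me3SiOCH2)2, Me3SiOTf (cat.), CH2Cl2, −78 → −20 °C; pyridine quench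
Reagents that add atoms: 1,2-bis(trimethylsilyloxy)ethane (C[Si](C)(C)OCCO[Si](C)(C)C)
Why: Noyori ketalisation should take the unhindered dialkyl ketone in preference to the hindered, deactivated β-keto ester carbonyl, which removes the acidic keto-methylene and the second enolisable ketone before the base and palladium steps.

Step 7
Reactants: 12 di-tert-butyl (4S)-2-[(2-butyl-1,3-dioxolan-2-yl)methyl]-3-oxo-4-pentylhexanedioate
Product: 13 di-tert-butyl (2Z,4S)-2-[(2-butyl-1,3-dioxolan-2-yl)methyl]-4-pentyl-3-{[(trifluoromethyl)sulfonyl]oxy}hex-2-enedioate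
Conditions: NaH, Et2O, 0 °C → rt; then Tf2O, −78 → 0 °C
Reagents that add atoms: trifluoromethanesulfonic anhydride (O=S(=O)(OS(=O)(=O)C(F)(F)F)C(F)(F)F)
Why: Enol triflate formation by O-sulfonylation of the chelated sodium enolate, in which sodium bridges the enolate oxygen and the ester carbonyl so that the triflate should form cis to the ester, the (Z) geometry needed for a cis diester.

Step 8
Reactants: 13 di-tert-butyl (2Z,4S)-2-[(2-butyl-1,3-dioxolan-2-yl)methyl]-4-pentyl-3-{[(trifluoromethyl)sulfonyl]oxy}hex-2-enedioate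
Product: 14 di-tert-butyl (2Z,4S)-2-[(2-butyl-1,3-dioxolan-2-yl)methyl]-3-(methoxycarbonyl)-4-pentylhex-2-enedioate
Conditions: Pd(OAc)2 (cat.), Ph2P(CH2)3PPh2, CO (1 atm), MeOH, Et3N, DMF, 60 °C
Reagents that add atoms: carbon monoxide ([C-]#[O+]); methanol (CO)
Why: Palladium-catalysed methoxycarbonylation of an enol triflate (oxidative addition to zerovalent palladium, CO insertion, methanolysis of the acyl palladium) should proceed with retention of alkene geometry and give the cis, maleate-type triester.

Step 9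
Reactants: 14 di-tert-butyl (2Z,4S)-2-[(2-butyl-1,3-dioxolan-2-yl)methyl]-3-(methoxycarbonyl)-4-pentylhex-2-enedioate
Product: 16 (3S)-3-[4-(2-oxohexyl)-2,5-dioxo-2,5-dihydrofuran-3-yl]octanoic acid, via methyl half-ester 15 (not isolated)
Conditions: TFA/CH2Cl2/H2O (10:9:1), 0 °C → rt; evaporate; PhMe, 50 °C
Reagents that add atoms: water (O)
Why: Acidolysis removes both tert-butyl esters and the dioxolane, after which the cis methyl hydrogen dialkylmaleate should close to the five-membered anhydride with loss of methanol (intramolecular acyl substitution favoured by the cis tetrasubstituted alkene), so that ring B and its ketone appear under non-basic conditions.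

Step 10
Reactants: 17 furan-3-ylmethanol
Product: 18 tert-butyl(furan-3-ylmethoxy)dimethylsilane
Conditions: TBSCl, imidazole, CH2Cl2, rt
Reagents that add atoms: tert-butyl(chloro)dimethylsilane (CC(C)(C)[Si](C)(C)Cl)
Why: Standard silylation of a primary alcohol, which keeps the hydroxyl from opening the anhydrides that follow.

Step 11
Reactants: 18 tert-butyl(furan-3-ylmethoxy)dimethylsilane
Product: 20 4-({[tert-butyl(dimethyl)silyl]oxy}methyl)-5-hydroxyfuran-2(5H)-one (racemic at C-5), via furan endoperoxide 19 (not isolated)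
Conditions: O2, hν (visible), tetraphenylporphyrin (cat.), iPr2NEt, CH2Cl2, −78 °C → rt
Reagents that add atoms: dioxygen (O=O)
Why: [4+2] cycloaddition of singlet oxygen to the furan followed by base-induced Kornblum–DeLaMare fragmentation of the endoperoxide should give the γ-hydroxybutenolide, and either regioisomer of it leads to the same anhydride in step 12.

Step 12
Reactants: 20 4-({[tert-butyl(dimethyl)silyl]oxy}methyl)-5-hydroxyfuran-2(5H)-one
Product: 21 3-({[tert-butyl(dimethyl)silyl]oxy}methyl)furan-2,5-dione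
Conditions: [C5H5NH][CrO3Cl], NaOAc, CH2Cl2, rt
Reagents that add atoms: none
Why: Lactol-to-lactone oxidation of the hemiacylal carbon by buffered hexavalent chromium should turn the γ-hydroxybutenolide into the maleic anhydride while the silyl ether survives.

Step 13
Reactants: 16 (3S)-3-[4-(2-oxohexyl)-2,5-dioxo-2,5-dihydrofuran-3-yl]octanoic acid; 21 3-({[tert-butyl(dimethyl)silyl]oxy}methyl)furan-2,5-dione
Product: 23 3-({[tert-butyl(dimethyl)silyl]oxy}methyl)-4-{(2S)-2-[4-(2-oxohexyl)-2,5-dioxo-2,5-dihydrofuran-3-yl]heptyl}-3-(pyridin-2-ylsulfanyl)oxolane-2,5-dione (mixture of ring diastereomers), via thiohydroxamate ester 22 (not isolated)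
Conditions: 1-hydroxypyridine-2(1H)-thione, DCC, CH2Cl2, 0 °C → rt, dark; then 21 (5 equiv), hν (tungsten lamp), CH2Cl2, 10–15 °C
Reagents that add atoms: 1-hydroxypyridine-2(1H)-thione (ON1C=CC=CC1=S)
Why: Barton decarboxylation: under visible light the O-acyl thiohydroxamate 22 loses CO2 to give the primary radical on the CH2 next to the stereocentre, which is nucleophilic and adds to the unsubstituted ring carbon C-4 of the electron-poor anhydride 21; the resulting tertiary α-carbonyl radical takes the 2-pyridylthio group from another molecule of 22 and so carries the chain. The closest known reaction type is the addition of Barton esters of aliphatic acids to citraconic anhydride followed by sulfoxide elimination, a known way to 2-alkyl-3-methylmaleic anhydrides. No ring is closed in this step. The two new centres in the oxolanedione ring are not controlled (group transfer trans to the new chain is expected on steric grounds) and do not matter because both become sp2 in step 14, while the (S) centre is untouched because the radical sits on the neighbouring carbon and no bond to the stereocentre is broken. The step needs regioselectivity for C-4 over the carbon bearing CH2OSi, which sterics and the stability of the tertiary radical should secure, and chemoselectivity over ring B and over direct capture of the radical by the thiocarbonyl group, which the tetrasubstituted hindered ring B alkene and a fivefold excess of 21 should secure.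

Step 14
Reactants: 23 3-({[tert-butyl(dimethyl)silyl]oxy}methyl)-4-{(2S)-2-[4-(2-oxohexyl)-2,5-dioxo-2,5-dihydrofuran-3-yl]heptyl}-3-(pyridin-2-ylsulfanyl)oxolane-2,5-dione
Product: 25 3-({[tert-butyl(dimethyl)silyl]oxy}methyl)-4-{(2S)-2-[4-(2-oxohexyl)-2,5-dioxo-2,5-dihydrofuran-3-yl]heptyl}furan-2,5-dione, via pyridyl sulfoxide 24 (not isolated)
Conditions: mCPBA (1.05 equiv), CH2Cl2, −78 °C; then rt
Reagents that add atoms: none
Why: Sulfide oxidation followed by thermal syn-elimination of the 2-pyridyl sulfoxide should take the acidic ring hydrogen α to the carbonyl (cis to sulfur after trans group transfer) and not a hydrogen of the CH2OSi group, since sulfoxide eliminations avoid forming enol ethers, which restores the tetrasubstituted double bond of ring A.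

Step 15
Reactants: 25 3-({[tert-butyl(dimethyl)silyl]oxy}methyl)-4-{(2S)-2-[4-(2-oxohexyl)-2,5-dioxo-2,5-dihydrofuran-3-yl]heptyl}furan-2,5-dione
Product: 26 3-(hydroxymethyl)-4-{(2S)-2-[4-(2-oxohexyl)-2,5-dioxo-2,5-dihydrofuran-3-yl]heptyl}furan-2,5-dione (CNP0537712.1)
Conditions: HF·pyridine, THF, 0 °C → rt; non-basic work-up
Reagents that add atoms: none
Why: Fluoride-mediated desilylation under anhydrous, weakly acidic conditions should free the alcohol, which cannot reach a ring A carbonyl while the planar anhydride is intact (lactonisation would need ring opening first), so the open hydroxymethyl anhydride is expected.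

**Compound list**

1 | (4R)-4-benzyl-1,3-oxazolidin-2-one | O=C1N[C@H](Cc2ccccc2)CO1 | starting material
2 | heptanoyl chloride | CCCCCCC(Cl)=O | starting material
3 | (4R)-4-benzyl-3-heptanoyl-1,3-oxazolidin-2-one | CCCCCCC(=O)N1[C@H](Cc2ccccc2)COC1=O | intermediate
4 | tert-butyl bromoacetate | BrCC(=O)OC(C)(C)C | starting material
5 | tert-butyl (3S)-3-{[(4R)-4-benzyl-2-oxo-1,3-oxazolidin-3-yl]carbonyl}octanoate | CCCCC[C@@H](CC(=O)OC(C)(C)C)C(=O)N1[C@H](Cc2ccccc2)COC1=O | intermediate
6 | (2S)-4-tert-butoxy-4-oxo-2-pentylbutanoic acid | CCCCC[C@@H](CC(=O)OC(C)(C)C)C(=O)O | intermediate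
7 | 3-tert-butoxy-3-oxopropanoic acid | OC(=O)CC(=O)OC(C)(C)C | starting material
8 | tert-butyl (3S)-3-(1H-imidazol-1-ylcarbonyl)octanoate (not isolated) | CCCCC[C@@H](CC(=O)OC(C)(C)C)C(=O)n1ccnc1 | intermediate
9 | di-tert-butyl (4S)-3-oxo-4-pentylhexanedioate | CCCCC[C@@H](CC(=O)OC(C)(C)C)C(=O)CC(=O)OC(C)(C)C | intermediate
10 | 1-bromohexan-2-one | CCCCC(=O)CBr | starting material
11 | di-tert-butyl (4S)-3-oxo-2-(2-oxohexyl)-4-pentylhexanedioate (C-2 epimers) | CCCCC[C@@H](CC(=O)OC(C)(C)C)C(=O)C(CC(=O)CCCC)C(=O)OC(C)(C)C | intermediate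
12 | di-tert-butyl (4S)-2-[(2-butyl-1,3-dioxolan-2-yl)methyl]-3-oxo-4-pentylhexanedioate (C-2 epimers) | CCCCC[C@@H](CC(=O)OC(C)(C)C)C(=O)C(CC1(CCCC)OCCO1)C(=O)OC(C)(C)C | intermediate
13 | di-tert-butyl (2Z,4S)-2-[(2-butyl-1,3-dioxolan-2-yl)methyl]-4-pentyl-3-{[(trifluoromethyl)sulfonyl]oxy}hex-2-enedioate | CCCCC[C@@H](CC(=O)OC(C)(C)C)/C(OS(=O)(=O)C(F)(F)F)=C(\CC1(CCCC)OCCO1)C(=O)OC(C)(C)C | intermediate
14 | di-tert-butyl (2Z,4S)-2-[(2-butyl-1,3-dioxolan-2-yl)methyl]-3-(methoxycarbonyl)-4-pentylhex-2-enedioate | CCCCC[C@@H](CC(=O)OC(C)(C)C)/C(C(=O)OC)=C(\CC1(CCCC)OCCO1)C(=O)OC(C)(C)C | intermediate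
15 | (2Z,4S)-3-(methoxycarbonyl)-2-(2-oxohexyl)-4-pentylhex-2-enedioic acid (not isolated) | CCCCC[C@@H](CC(=O)O)/C(C(=O)OC)=C(\CC(=O)CCCC)C(=O)O | intermediate
16 | (3S)-3-[4-(2-oxohexyl)-2,5-dioxo-2,5-dihydrofuran-3-yl]octanoic acid | CCCCC[C@@H](CC(=O)O)C1=C(CC(=O)CCCC)C(=O)OC1=O | intermediate
17 | furan-3-ylmethanol | OCc1ccoc1 | starting material
18 | tert-butyl(furan-3-ylmethoxy)dimethylsilane | CC(C)(C)[Si](C)(C)OCc1ccoc1 | intermediate
19 | tert-butyl(dimethyl)[(2,3,7-trioxabicyclo[2.2.1]hept-5-en-5-yl)methoxy]silane (not isolated) | CC(C)(C)[Si](C)(C)OCC1=CC2OOC1O2 | intermediate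
20 | 4-({[tert-butyl(dimethyl)silyl]oxy}methyl)-5-hydroxyfuran-2(5H)-one | CC(C)(C)[Si](C)(C)OCC1=CC(=O)OC1O | intermediate
21 | 3-({[tert-butyl(dimethyl)silyl]oxy}methyl)furan-2,5-dione | CC(C)(C)[Si](C)(C)OCC1=CC(=O)OC1=O | intermediate
22 | 2-thioxopyridin-1(2H)-yl (3S)-3-[4-(2-oxohexyl)-2,5-dioxo-2,5-dihydrofuran-3-yl]octanoate (not isolated) | CCCCC[C@@H](CC(=O)ON1C=CC=CC1=S)C2=C(CC(=O)CCCC)C(=O)OC2=O | intermediate
23 | 3-({[tert-butyl(dimethyl)silyl]oxy}methyl)-4-{(2S)-2-[4-(2-oxohexyl)-2,5-dioxo-2,5-dihydrofuran-3-yl]heptyl}-3-(pyridin-2-ylsulfanyl)oxolane-2,5-dione (ring diastereomers) | CCCCC[C@@H](CC1C(=O)OC(=O)C1(CO[Si](C)(C)C(C)(C)C)Sc2ccccn2)C3=C(CC(=O)CCCC)C(=O)OC3=O | intermediate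
24 | 3-({[tert-butyl(dimethyl)silyl]oxy}methyl)-4-{(2S)-2-[4-(2-oxohexyl)-2,5-dioxo-2,5-dihydrofuran-3-yl]heptyl}-3-(pyridin-2-ylsulfinyl)oxolane-2,5-dione (not isolated) | CCCCC[C@@H](CC1C(=O)OC(=O)C1(CO[Si](C)(C)C(C)(C)C)S(=O)c2ccccn2)C3=C(CC(=O)CCCC)C(=O)OC3=O | intermediate
25 | 3-({[tert-butyl(dimethyl)silyl]oxy}methyl)-4-{(2S)-2-[4-(2-oxohexyl)-2,5-dioxo-2,5-dihydrofuran-3-yl]heptyl}furan-2,5-dione | CCCCC[C@@H](CC1=C(CO[Si](C)(C)C(C)(C)C)C(=O)OC1=O)C2=C(CC(=O)CCCC)C(=O)OC2=O | intermediate
26 | 3-(hydroxymethyl)-4-{(2S)-2-[4-(2-oxohexyl)-2,5-dioxo-2,5-dihydrofuran-3-yl]heptyl}furan-2,5-dione | CCCCC[C@@H](CC1=C(CO)C(=O)OC1=O)C2=C(CC(=O)CCCC)C(=O)OC2=O | target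

**Count**

Total steps: 15. Longest linear sequence: 12 steps (steps 1–9, then 13–15); steps 10–12 make the ring A acceptor in a side branch.

**Steps most likely to fail**

Step 13. The primary radical may be lost before it adds to 21, by hydrogen transfer through a six-membered transition state from the doubly activated CH2 between ring B and the ketone; the same acidic methylene may also disturb formation of the thiohydroxamate ester. The fallback moves the radical event to a precursor whose ketone is still masked and reverses the order of unmasking. It sets out from 14: anhydrous TFA in CH2Cl2 at 0 °C (no water) should remove the two tert-butyl esters and leave the dioxolane, giving the ketal diacid half-ester (2Z,4S)-2-[(2-butyl-1,3-dioxolan-2-yl)methyl]-3-(methoxycarbonyl)-4-pentylhex-2-enedioic acid F1, which closes with loss of methanol to the ketal anhydride acid F2. F2 is esterified as in step 13 to its thiohydroxamate ester F3 and photolysed with 21 to the ketal adduct F4. Oxidation as in step 14 gives the ketal sulfoxide F5 and, after syn-elimination, the ketal silyl ether F6. TFA/H2O/THF at 0 °C then removes dioxolane and silyl ether together, and the fallback comes back to the route at 26.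

Step 7. Chelation of the crowded enolate may be lost, or O-sulfonylation may be slow, so that the E enol triflate forms and the diester ends up trans and cannot close in step 9. The fallback fixes the geometry by photoequilibration of the alkene instead of by enolate control. It sets out from 12: the E enol triflate F7 (isolated from the triflation mixture) is carbonylated as in step 8 to the trans triester F8. Triplet-sensitised E/Z isomerisation of F8 (benzophenone, hν 350 nm, benzene; the substrate has no ketone chromophore at this stage) should give a photostationary mixture from which the cis triester is separated and the trans isomer recycled. The fallback comes back to the route at 14.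

Step 8. With branched substituents on both sides of the triflate carbon, CO insertion or methanolysis of the acyl palladium may be slow, so that reduction of the triflate or loss of alkene geometry takes over. The fallback brings in the carboxyl carbon by C–C coupling as a masked ester instead of by CO insertion. It sets out from 13: Stille coupling with tributyl(1-ethoxyvinyl)stannane (Pd(PPh3)4, LiCl, dioxane, 90 °C) should give the 2-ethoxydiene F9 with retention of geometry. Ozonolysis (O3, CH2Cl2, −78 °C; Me2S) should cleave only the electron-rich enol ether double bond and give the ethyl triester F10. Under the conditions of step 9, F10 gives the ethyl half-ester F11, which closes with loss of ethanol, and the fallback comes back to the route at 16.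

**Further compounds**

F1 | step 13 | (2Z,4S)-2-[(2-butyl-1,3-dioxolan-2-yl)methyl]-3-(methoxycarbonyl)-4-pentylhex-2-enedioic acid | CCCCC[C@@H](CC(=O)O)/C(C(=O)OC)=C(\CC1(CCCC)OCCO1)C(=O)O
F2 | step 13 | (3S)-3-{4-[(2-butyl-1,3-dioxolan-2-yl)methyl]-2,5-dioxo-2,5-dihydrofuran-3-yl}octanoic acid | CCCCC[C@@H](CC(=O)O)C1=C(CC2(CCCC)OCCO2)C(=O)OC1=O
F3 | step 13 | 2-thioxopyridin-1(2H)-yl (3S)-3-{4-[(2-butyl-1,3-dioxolan-2-yl)methyl]-2,5-dioxo-2,5-dihydrofuran-3-yl}octanoate | CCCCC[C@@H](CC(=O)ON1C=CC=CC1=S)C2=C(CC3(CCCC)OCCO3)C(=O)OC2=O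
F4 | step 13 | 3-({[tert-butyl(dimethyl)silyl]oxy}methyl)-4-[(2S)-2-{4-[(2-butyl-1,3-dioxolan-2-yl)methyl]-2,5-dioxo-2,5-dihydrofuran-3-yl}heptyl]-3-(pyridin-2-ylsulfanyl)oxolane-2,5-dione | CCCCC[C@@H](CC1C(=O)OC(=O)C1(CO[Si](C)(C)C(C)(C)C)Sc2ccccn2)C3=C(CC4(CCCC)OCCO4)C(=O)OC3=O
F5 | step 13 | 3-({[tert-butyl(dimethyl)silyl]oxy}methyl)-4-[(2S)-2-{4-[(2-butyl-1,3-dioxolan-2-yl)methyl]-2,5-dioxo-2,5-dihydrofuran-3-yl}heptyl]-3-(pyridin-2-ylsulfinyl)oxolane-2,5-dione | CCCCC[C@@H](CC1C(=O)OC(=O)C1(CO[Si](C)(C)C(C)(C)C)S(=O)c2ccccn2)C3=C(CC4(CCCC)OCCO4)C(=O)OC3=O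
F6 | step 13 | 3-({[tert-butyl(dimethyl)silyl]oxy}methyl)-4-[(2S)-2-{4-[(2-butyl-1,3-dioxolan-2-yl)methyl]-2,5-dioxo-2,5-dihydrofuran-3-yl}heptyl]furan-2,5-dione | CCCCC[C@@H](CC1=C(CO[Si](C)(C)C(C)(C)C)C(=O)OC1=O)C2=C(CC3(CCCC)OCCO3)C(=O)OC2=O
F7 | step 7 | di-tert-butyl (2E,4S)-2-[(2-butyl-1,3-dioxolan-2-yl)methyl]-4-pentyl-3-{[(trifluoromethyl)sulfonyl]oxy}hex-2-enedioate | CCCCC[C@@H](CC(=O)OC(C)(C)C)/C(OS(=O)(=O)C(F)(F)F)=C(/CC1(CCCC)OCCO1)C(=O)OC(C)(C)C
F8 | step 7 | di-tert-butyl (2E,4S)-2-[(2-butyl-1,3-dioxolan-2-yl)methyl]-3-(methoxycarbonyl)-4-pentylhex-2-enedioate | CCCCC[C@@H](CC(=O)OC(C)(C)C)/C(C(=O)OC)=C(/CC1(CCCC)OCCO1)C(=O)OC(C)(C)C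
F9 | step 8 | di-tert-butyl (2Z,4S)-2-[(2-butyl-1,3-dioxolan-2-yl)methyl]-3-(1-ethoxyethenyl)-4-pentylhex-2-enedioate | CCCCC[C@@H](CC(=O)OC(C)(C)C)/C(C(=C)OCC)=C(\CC1(CCCC)OCCO1)C(=O)OC(C)(C)C
F10 | step 8 | di-tert-butyl (2Z,4S)-2-[(2-butyl-1,3-dioxolan-2-yl)methyl]-3-(ethoxycarbonyl)-4-pentylhex-2-enedioate | CCCCC[C@@H](CC(=O)OC(C)(C)C)/C(C(=O)OCC)=C(\CC1(CCCC)OCCO1)C(=O)OC(C)(C)C
F11 | step 8 | (2Z,4S)-3-(ethoxycarbonyl)-2-(2-oxohexyl)-4-pentylhex-2-enedioic acid | CCCCC[C@@H](CC(=O)O)/C(C(=O)OCC)=C(\CC(=O)CCCC)C(=O)O
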